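## The problem

- **Ring system.** The target is a 6,7-dihydro-1H-isochromen-8(5H)-one. A cyclohexenone (ring A) is fused through the tetrasubstituted C4a=C8a double bond to a 2H-pyran (ring B), so that O2–C3=C4–C4a=C8a–C8=O is one push–pull dienone.
- **Stereocentres.** There are four, in two isolated pairs: the cis-related C6 (secondary, acylated) and C7 (tertiary carbinol bearing the methyl group) on ring A, and the trans-epoxide carbons C2' and C3' of the side chain on C3.
- **Control.** A C6 oxygen can direct the creation of C7 on a six-membered template. Nothing in ring A can control the remote epoxide, so it has to arrive as an enantiopure fragment.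
- **Fragile groups.** The vinyl epoxide on the electron-rich dienol ether is sensitive to acid and to zerovalent palladium. The 2H-pyran dienone is sensitive to acid and hard nucleophiles. In the C6–C7–C8 array the C6–C7 bond can break by retro-aldol, and the C6 oxygen can be lost by vinylogous elimination through C5. The resorcinol is free. The hindered orsellinate should therefore go on late and be unmasked with buffered fluoride.
- **Where the difficulty lies.** Ring B closes easily once C8a carries a CH2O unit and C4a a two-carbon unit at the alkyne oxidation level. The hard part is an enantiopure ring A with cis C6/C7 oxygens and a C8 carbonyl distinguished from C4a.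
- **Enabling feature.** C5 (CH2), C6 (CH–O), C7 (C(CH3)–OH) and C8 (C=O) stand in a row and match C2 to C5 of a 2-deoxy-4-C-methyl-hexopyranose. Sugar C6 and C1 are then C8a and C4a. Excising the ring oxygen and joining C6 to C1 (Ferrier carbocyclisation of the hex-5-enopyranoside) converts the sugar into ring A.

## Retrosynthesis

**Ester C(=O)–O6 bond.** Target 31 is traced to its bis-silyl ether 30 and then, by cutting the ester bond, to diol 26 and aroyl chloride 29. The latter comes from the persilylated acid 28 and orsellinic acid 27. The ester is attached last because an acyloxy group at C6 would be the best leaving group in the molecule during every basic step, and phenol protection would otherwise have to survive the whole sequence. The forward reaction must acylate the secondary C6 hydroxyl beside the free tertiary C7 hydroxyl and then release two phenols without touching epoxide or dienone.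

**Ring B, O2–C3 bond.** Diol 26 is opened at O2–C3 to the ynenone 23 (through 24 and 25). This cut is preferred to O2–C1 or to closing C4–C4a last. In 23 the distal alkyne carbon is the δ-position of an extended acceptor, so a C1 alkoxide can only add 6-endo. The precursor is monocyclic and contains every carbon of the target core. The forward step needs only fluoride.

**C4–C4a bond.** Ynenone 23 is cut between the sp and sp2 carbons into the vinylogous acyl triflate 18 and the epoxy alkyne 22. The coupling is between a ring A piece carrying both stereocentres and a five-carbon piece carrying the epoxide, so each stereochemical pair is made separately. Alkyne 22 goes back through aldehyde 21 to epoxy alcohol 20 and to (E)-but-2-en-1-ol 19 by asymmetric epoxidation.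

**C8a–C1 bond and the C4a leaving group.** Triflate 18 comes from dione 17, which comes from β-hydroxy ketone 16, silyl ether 14, hydroxymethyl enone 13 and enone 12. The C8a–C1 bond is cut as a Morita–Baylis–Hillman hydroxymethylation, the most reliable way to put one carbon on the α-position of a cyclohexenone. The price is that the C4a oxygen must be put back by conjugate borylation–oxidation. A direct aldol on the β-hydroxy ketone 10 would be shorter but would run through a β-oxygenated enolate (kept as a reserve idea only). The forward sequence must end with sulfonylation of the dione at the oxygen on C4a, away from the quaternary C7.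

**Ring A, C8a–C4a bond (key cut).** Enone 12 comes from the β-hydroxy ketone 10, which is disconnected between C8a and C4a to the hex-5-enopyranoside 8. Any aldol-type closure in ring A could in principle be used, but only this one lets a hexose supply C5–C8 with both oxygens in place. The ketone can enolise in one direction only. The precursor is a protected sugar with two stereocentres that are already correct.

**Sugar.** Enol ether 8 is traced through iodide 7 and alcohol 6 to the branched glycoside 5. Cutting the C4–CH3 bond (sugar numbering) leads to ketone 4, then to glycoside 3, the bis-silyl glycal 2 and D-glucal 1. The methyl addition must give the axial tertiary hydroxyl, cis to O3. Everything else is protecting-group and leaving-group work with well-known regioselectivity.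

## Roads not taken

**Alternative 1:** ring A by nickel-catalysed insertion of an alkyne into a cyclobutanone.
- **Cut.** The C8–C8a and C4a–C5 bonds.
- **Forward step.** A zerovalent nickel–phosphine catalyst would couple the carbonyl of cyclobutanone A2 with the diyne A3, cleave C8–C5 by β-carbon elimination and form C4a–C5 by reductive elimination to give A1.
- **Merits.** One step would deliver the tetrasubstituted enone with the CH2O unit on C8a and an alkyne on C4a. It would replace steps 8 to 14 and 17 of the chosen route. On step count it is clearly better.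
- **Weak points.** A2 is a strained, enantiopure cis-dioxygenated cyclobutanone with a tertiary centre and has no obvious chiral-pool source. β-Carbon elimination could also cleave the bond to the quaternary C7. The regiochemistry of diyne insertion rests on the directing effect of the second alkyne. The silylalkyne of A1 would still have to be turned into the epoxide-bearing side chain, most likely by late reagent-controlled epoxidation of an enyne.
- **Comparison.** The chosen plan sets against the shorter sequence a secure origin of C6 and C7 in D-glucal, a ring closure with no regiochemical choice, and an epoxide brought in ready-made as 22.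

**Alternative 2:** ring B by formal [3+3] annulation.
- **Cut.** The C4–C4a and O2–C1 bonds.
- **Forward step.** The lithium enolate of epoxy ketone A6 would displace chloride from the chloro enone acetate A5. Base would expel acetate through the dienolate, and the 1-oxatriene would close by oxa-6π electrocyclisation to A4, the bis-silyl ether of 26.
- **Merits.** Ring B forms in one flask without palladium. A6 is one step from (E)-pent-3-en-2-one, whereas 22 takes two steps and is more volatile. In these respects it is better.
- **Weak points.** A hard lithium enolate can add 1,2 to the carbonyl. The coupled product is acidic and consumes enolate. The same base can deprotonate C5 and expel the C6 silyloxy group. A5 has to be made through a 2-(acyloxymethyl)-1,3-dione, which tends to lose its oxygen substituent. The alternative says nothing about how ring A is made.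
- **Comparison.** The chosen plan forms C4–C4a by a Sonogashira coupling, which is indifferent to these acidity problems, and closes O2–C3 where conjugation dictates the regiochemistry. It pays with one more fragment step.

**Alternative 3:** ring A by α-ketol ring expansion.
- **Cut.** The C6–C7 bond.
- **Forward step.** A chelating Lewis acid would promote the 1,2-shift of C6 from C8 to the acetyl carbon in the acetylcyclopentenol A8. This expands the five-membered ring and creates C7, giving A7. A7 is identical with compound 23, so the endgame would be shared.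
- **Merits.** C7 is set in the same step that builds the ring, and the route meets the chosen one at a late intermediate. If A8 were short to make, this road would be shorter.
- **Weak points.** The sp2 carbon C8a can migrate in competition with C6. The configuration at C7 depends on the chelate geometry and on the configuration of the carbinol in A8, which needs its own asymmetric synthesis together with C6. The Lewis acid must spare a propargylic epoxide.
- **Comparison.** The chosen plan takes C6 from the sugar and sets C7 by an addition whose facial preference is known for pyranosid-4-uloses. The epoxide is introduced only after all Lewis-acidic and oxidative steps on ring A.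

Key step: step 8

Remarks on the chemistry:
- Isochromene numbering (C1, O2, C3, C4, C4a, C5 to C8, C8a) is used for the target and for the corresponding carbons of carbocyclic intermediates. Pyranosides carry sugar numbering.
- D-Glucal is taken as the commercial form of the 2-deoxy-D-arabino-hexose skeleton.
- Compounds 15 and 16 are diastereomer mixtures at two centres that later become sp2.

## Route

Step 1
Reactants: 1 D-glucal (1,5-anhydro-2-deoxy-D-arabino-hex-1-enitol)
Product: 2 3,6-bis-O-(tert-butyldimethylsilyl)-D-glucal
Conditions: TBSCl (2.2 equiv), imidazole, DMF, 0 °C → rt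
Reagents that add atoms: tert-butyldimethylsilyl chloride, CC(C)(C)[Si](C)(C)Cl
Why: Regioselective silylation: the primary O6 and the allylic O3 react before O4, which is flanked on both sides; this is the standard 3,6-disilylation of D-glucal and leaves only the C4 hydroxyl free.

Step 2
Reactants: 2 3,6-bis-O-(tert-butyldimethylsilyl)-D-glucal
Product: 3 methyl 3,6-bis-O-(tert-butyldimethylsilyl)-2-deoxy-α-D-arabino-hexopyranoside
Conditions: MeOH (5 equiv), Ph3P·HBr (5 mol %), CH2Cl2, rt
Reagents that add atoms: methanol, CO
Why: Acid-catalysed addition of an alcohol to a glycal through the C1 oxocarbenium ion; axial attack and the anomeric effect should give the α-glycoside, and a silyl ether at C3 is too poor a leaving group for allylic rearrangement. The anomeric centre is lost in step 8, so any β-anomer can be carried along.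

Step 3
Reactants: 3 methyl 3,6-bis-O-(tert-butyldimethylsilyl)-2-deoxy-α-D-arabino-hexopyranoside
Product: 4 methyl 3,6-bis-O-(tert-butyldimethylsilyl)-2-deoxy-α-D-threo-hexopyranosid-4-ulose
Conditions: Dess–Martin periodinane, NaHCO3, CH2Cl2, 0 °C → rt
Reagents that add atoms: none
Why: Dess–Martin oxidation of the only free hydroxyl; the buffered, non-basic medium should avoid epimerisation at C3 or C5 and β-elimination of the C6 silyloxy group.

Step 4
Reactants: 4 methyl 3,6-bis-O-(tert-butyldimethylsilyl)-2-deoxy-α-D-threo-hexopyranosid-4-ulose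
Product: 5 methyl 3,6-bis-O-(tert-butyldimethylsilyl)-2-deoxy-4-C-methyl-α-D-lyxo-hexopyranoside
Conditions: MeMgBr, Et2O, −78 °C
Reagents that add atoms: methylmagnesium bromide, C[Mg]Br
Why: Grignard addition to a pyranosid-4-ulose; attack along the equatorial direction, anti to the C5–O5 bond and away from the axial lone pair of the ring oxygen, is the usual course for 4-uloses (the same sense that turns gluco into galacto on hydride reduction). It should place the methyl group equatorial and the new hydroxyl axial, cis to O3, which sets C7 of the target.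

Step 5
Reactants: 5 methyl 3,6-bis-O-(tert-butyldimethylsilyl)-2-deoxy-4-C-methyl-α-D-lyxo-hexopyranoside
Product: 6 methyl 3-O-(tert-butyldimethylsilyl)-2-deoxy-4-C-methyl-α-D-lyxo-hexopyranoside
Conditions: HF·pyridine, pyridine, THF, 0 °C
Reagents that add atoms: none
Why: Selective desilylation: a primary silyl ether is cleaved much faster than the secondary one next to the quaternary centre, and the pyridine buffer protects the acid-labile 2-deoxy glycoside.

Step 6
Reactants: 6 methyl 3-O-(tert-butyldimethylsilyl)-2-deoxy-4-C-methyl-α-D-lyxo-hexopyranoside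
Product: 7 methyl 3-O-(tert-butyldimethylsilyl)-2,6-dideoxy-6-iodo-4-C-methyl-α-D-lyxo-hexopyranoside
Conditions: PPh3, I2, imidazole, toluene, rt → 60 °C
Reagents that add atoms: iodine, II
Why: Appel-type iodination of the primary alcohol through its alkoxyphosphonium salt; the tertiary hydroxyl does not react.

Step 7
Reactants: 7 methyl 3-O-(tert-butyldimethylsilyl)-2,6-dideoxy-6-iodo-4-C-methyl-α-D-lyxo-hexopyranoside
Product: 8 methyl 3-O-(tert-butyldimethylsilyl)-2,6-dideoxy-4-C-methyl-β-L-erythro-hex-5-enopyranoside
Conditions: DBU, THF, 65 °C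
Reagents that add atoms: none
Why: E2 dehydroiodination across C5–C6, the standard entry to hex-5-enopyranosides; the free tertiary hydroxyl could only close a four-membered ether and should not compete.

Step 8
Reactants: 8 methyl 3-O-(tert-butyldimethylsilyl)-2,6-dideoxy-4-C-methyl-β-L-erythro-hex-5-enopyranoside
Product: 10 (2R,3R,5R)-3-(tert-butyldimethylsilyloxy)-2,5-dihydroxy-2-methylcyclohexan-1-one, via mercurio keto-aldehyde 9 (not isolated)
Conditions: Hg(OCOCF3)2 (5 mol %), acetone/H2O (4:1), rt
Reagents that add atoms: water, O; mercury bis(trifluoroacetate), FC(F)(F)C(=O)O[Hg]OC(=O)C(F)(F)F (retained only in intermediate 9)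
Why: Ferrier carbocyclisation: divalent mercury adds to the exocyclic enol ether at sugar C6 and water at C5, the hemiketal collapses to the C5 ketone, the C1 hemiacetal loses methanol, and the α-mercurio ketone adds to the unveiled aldehyde while the mercury salt is released for the next turnover. The closure is a 6-(enolendo)-exo-trig aldol that forms the C8a–C4a bond and ring A; the closest known reaction type is the catalytic-mercury Ferrier carbocyclisation of hex-5-enopyranosides, 2-deoxy substrates included. Regiochemistry is not in question, because the ketone is flanked by the quaternary C7 and can enolise only towards the mercurated carbon. The one new stereocentre, the C4a carbinol, is set by a chair-like transition state that keeps the silyloxy group equatorial, so the hydroxyl is expected mainly trans to it (5R); either epimer serves, since the centre is removed in step 9. C6 and C7 pass unchanged from sugar C3 and C4. The step needs chemoselective oxymercuration of the enol ether ahead of acid hydrolysis of the glycoside and without loss of the silyl ether; the nearly neutral medium and the low loading of Hg(OCOCF3)2 should secure this, and the tertiary hydroxyl is inert.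

Step 9
Reactants: 10 (2R,3R,5R)-3-(tert-butyldimethylsilyloxy)-2,5-dihydroxy-2-methylcyclohexan-1-one
Product: 12 (5R,6R)-5-(tert-butyldimethylsilyloxy)-6-hydroxy-6-methylcyclohex-2-en-1-one, via mesylate 11 (not isolated)
Conditions: MsCl (1.1 equiv), Et3N, CH2Cl2, 0 °C → rt
Reagents that add atoms: methanesulfonyl chloride, CS(=O)(=O)Cl (retained only in intermediate 11)
Why: Mesylation of the secondary β-hydroxyl followed by E1cB elimination under the same amine base, the usual dehydration of Ferrier products; the tertiary α-hydroxyl is sulfonylated much more slowly and the C4a stereocentre disappears.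

Step 10
Reactants: 12 (5R,6R)-5-(tert-butyldimethylsilyloxy)-6-hydroxy-6-methylcyclohex-2-en-1-one
Product: 13 (5R,6R)-5-(tert-butyldimethylsilyloxy)-6-hydroxy-2-(hydroxymethyl)-6-methylcyclohex-2-en-1-one
Conditions: 37% aq. HCHO, DMAP (20 mol %), THF/H2O (1:1), rt
Reagents that add atoms: formaldehyde, C=O
Why: Morita–Baylis–Hillman hydroxymethylation: the nucleophilic amine adds to the unsubstituted β-carbon, the enolate captures formaldehyde at C8a and the catalyst is expelled; this forms the C8a–C1 bond under conditions too mild to deprotonate C5.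

Step 11
Reactants: 13 (5R,6R)-5-(tert-butyldimethylsilyloxy)-6-hydroxy-2-(hydroxymethyl)-6-methylcyclohex-2-en-1-one
Product: 14 (5R,6R)-5-(tert-butyldimethylsilyloxy)-2-[(tert-butyldimethylsilyloxy)methyl]-6-hydroxy-6-methylcyclohex-2-en-1-one
Conditions: TBSCl, imidazole, CH2Cl2, 0 °C
Reagents that add atoms: tert-butyldimethylsilyl chloride, CC(C)(C)[Si](C)(C)Cl
Why: Silylation of the primary allylic alcohol; the tertiary hydroxyl is not silylated by the chloride under these conditions.

Step 12
Reactants: 14 (5R,6R)-5-(tert-butyldimethylsilyloxy)-2-[(tert-butyldimethylsilyloxy)methyl]-6-hydroxy-6-methylcyclohex-2-en-1-one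
Product: 16 (2R,3R)-3-(tert-butyldimethylsilyloxy)-6-[(tert-butyldimethylsilyloxy)methyl]-2,5-dihydroxy-2-methylcyclohexan-1-one, via β-boryl ketone 15 (not isolated)
Conditions: B2pin2, CuCl (5 mol %), NaOt-Bu (10 mol %), DPEphos (5 mol %), MeOH (2 equiv), THF, rt; then NaBO3·4H2O, THF/H2O, rt
Reagents that add atoms: bis(pinacolato)diboron, CC1(C)OB(OC1(C)C)B1OC(C)(C)C(C)(C)O1 (boron retained only in intermediate 15); sodium perborate, [Na+].[O-]OB=O (oxygen of the new hydroxyl)
Why: Copper-catalysed conjugate borylation of an α-substituted cyclic enone, with methanol protonating the copper enolate before it can expel the silyloxy group, then perborate oxidation of the C–B bond with retention; this returns the oxygen to C4a, and the configurations at C4a and C8a do not matter.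

Step 13
Reactants: 16 (2R,3R)-3-(tert-butyldimethylsilyloxy)-6-[(tert-butyldimethylsilyloxy)methyl]-2,5-dihydroxy-2-methylcyclohexan-1-one
Product: 17 (4R,5R)-5-(tert-butyldimethylsilyloxy)-2-[(tert-butyldimethylsilyloxy)methyl]-4-hydroxy-4-methylcyclohexane-1,3-dione
Conditions: Dess–Martin periodinane, NaHCO3, CH2Cl2, rt; used without storage
Reagents that add atoms: none
Why: Dess–Martin oxidation of a β-hydroxy ketone to the 1,3-diketone; the tertiary hydroxyl cannot be oxidised, and the enolised dione is taken on at once to avoid loss of the silyloxymethyl oxygen.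

Step 14
Reactants: 17 (4R,5R)-5-(tert-butyldimethylsilyloxy)-2-[(tert-butyldimethylsilyloxy)methyl]-4-hydroxy-4-methylcyclohexane-1,3-dione
Product: 18 (4R,5R)-5-(tert-butyldimethylsilyloxy)-2-[(tert-butyldimethylsilyloxy)methyl]-4-hydroxy-4-methyl-3-oxocyclohex-1-en-1-yl trifluoromethanesulfonate
Conditions: Tf2O (1.1 equiv), Et3N, CH2Cl2, −78 °C
Reagents that add atoms: trifluoromethanesulfonic anhydride, FC(F)(F)S(=O)(=O)OS(=O)(=O)C(F)(F)F
Why: O-Sulfonylation of the dione enolate to a vinylogous acyl triflate; the oxygen on C4a is remote from the quaternary C7, and the C8 carbonyl is held by a hydrogen bond to the C7 hydroxyl, so the leaving group should end on C4a with the carbonyl at C8.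

Step 15
Reactants: 19 (E)-but-2-en-1-ol
Product: 20 [(2R,3R)-3-methyloxiran-2-yl]methanol
Conditions: Ti(OiPr)4 (5 mol %), D-(−)-diisopropyl tartrate (6 mol %), t-BuOOH, 4 Å MS, CH2Cl2, −20 °C; non-aqueous work-up
Reagents that add atoms: tert-butyl hydroperoxide, CC(C)(C)OO
Why: Sharpless asymmetric epoxidation; the D-(−)-tartrate ligand directs oxygen to the face that gives the (2R,3R) epoxide, and the E-alkene fixes the trans relationship, so both epoxide stereocentres of the target are set here.

Step 16
Reactants: 20 [(2R,3R)-3-methyloxiran-2-yl]methanol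
Product: 22 (2R,3R)-2-ethynyl-3-methyloxirane, via epoxy aldehyde 21 (not isolated)
Conditions: TEMPO (10 mol %), PhI(OAc)2, CH2Cl2, rt; then MeOH, K2CO3, dimethyl (1-diazo-2-oxopropyl)phosphonate, 0 °C → rt; product kept as a solution
Reagents that add atoms: dimethyl (1-diazo-2-oxopropyl)phosphonate, COP(=O)(OC)C(=[N+]=[N-])C(C)=O
Why: Oxoammonium oxidation to the aldehyde, then Ohira–Bestmann (Seyferth–Gilbert) homologation to the terminal alkyne; the epoxide carbon next to the carbonyl has a cyclopropane-like C–H and should keep its configuration under carbonate, and telescoping avoids isolating the volatile, water-soluble aldehyde.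

Step 17
Reactants: 18 (4R,5R)-5-(tert-butyldimethylsilyloxy)-2-[(tert-butyldimethylsilyloxy)methyl]-4-hydroxy-4-methyl-3-oxocyclohex-1-en-1-yl trifluoromethanesulfonate; 22 (2R,3R)-2-ethynyl-3-methyloxirane
Product: 23 (5R,6R)-5-(tert-butyldimethylsilyloxy)-2-[(tert-butyldimethylsilyloxy)methyl]-6-hydroxy-6-methyl-3-{[(2R,3R)-3-methyloxiran-2-yl]ethynyl}cyclohex-2-en-1-one
Conditions: PdCl2(PPh3)2 (5 mol %), CuI (10 mol %), i-Pr2NEt, THF, 0 °C → rt
Reagents that add atoms: none
Why: Sonogashira coupling forms the C4–C4a bond; the electron-poor vinylogous acyl triflate undergoes oxidative addition at or below room temperature, well before the propargylic epoxide can ionise, and the amine base leaves the silyl ethers and the α-ketol untouched.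

Step 18
Reactants: 23 (5R,6R)-5-(tert-butyldimethylsilyloxy)-2-[(tert-butyldimethylsilyloxy)methyl]-6-hydroxy-6-methyl-3-{[(2R,3R)-3-methyloxiran-2-yl]ethynyl}cyclohex-2-en-1-one
Product: 26 (6R,7R)-6,7-dihydroxy-7-methyl-3-[(2S,3R)-3-methyloxiran-2-yl]-6,7-dihydro-1H-isochromen-8(5H)-one, via primary alcohol 24 (not isolated), via silyl ether 25 (not isolated)
Conditions: TBAF (3 equiv), THF, 0 °C → rt
Reagents that add atoms: none
Why: Fluoride cleaves the primary silyl ether first; the C1 alkoxide adds to the distal alkyne carbon C3 in a 6-endo-dig oxa-Michael (1,6-conjugate) addition and protonation at C4 gives the 2H-pyran, closing ring B, while 5-exo attack at C4 would be an anti-Michael addition with no stabilised anion. The slower cleavage of the C6 silyl ether then frees the diol; the epoxide descriptor changes from 2R to 2S only through substituent priorities.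

Step 19
Reactants: 27 orsellinic acid (2,4-dihydroxy-6-methylbenzoic acid)
Product: 28 tert-butyldimethylsilyl 2,4-bis(tert-butyldimethylsilyloxy)-6-methylbenzoate
Conditions: TBSCl (3.5 equiv), imidazole, DMF, rt
Reagents that add atoms: tert-butyldimethylsilyl chloride, CC(C)(C)[Si](C)(C)Cl
Why: Exhaustive silylation of the acid and both phenols gives a single non-acidic derivative in which the silyl ester is the latent acid chloride.

Step 20
Reactants: 28 tert-butyldimethylsilyl 2,4-bis(tert-butyldimethylsilyloxy)-6-methylbenzoate; 26 (6R,7R)-6,7-dihydroxy-7-methyl-3-[(2S,3R)-3-methyloxiran-2-yl]-6,7-dihydro-1H-isochromen-8(5H)-one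
Product: 30 (6R,7R)-7-hydroxy-7-methyl-3-[(2S,3R)-3-methyloxiran-2-yl]-8-oxo-5,6,7,8-tetrahydro-1H-isochromen-6-yl 2,4-bis(tert-butyldimethylsilyloxy)-6-methylbenzoate, via acid chloride 29 (not isolated)
Conditions: (COCl)2, DMF (cat.), CH2Cl2, 0 °C → rt, then evaporation; then 26, Et3N, DMAP, CH2Cl2, 0 °C → rt
Reagents that add atoms: oxalyl chloride, ClC(=O)C(Cl)=O (chlorine retained only in intermediate 29)
Why: A silyl ester is converted into the acid chloride by the chloroiminium reagent without free HCl, so the aryl silyl ethers survive; DMAP-catalysed acylation then takes the secondary C6 hydroxyl with retention, since the tertiary C7 hydroxyl is too hindered for this 2,6-disubstituted aroyl donor.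

Step 21
Reactants: 30 (6R,7R)-7-hydroxy-7-methyl-3-[(2S,3R)-3-methyloxiran-2-yl]-8-oxo-5,6,7,8-tetrahydro-1H-isochromen-6-yl 2,4-bis(tert-butyldimethylsilyloxy)-6-methylbenzoate
Product: 31 (6R,7R)-7-hydroxy-7-methyl-3-[(2S,3R)-3-methyloxiran-2-yl]-8-oxo-5,6,7,8-tetrahydro-1H-isochromen-6-yl 2,4-dihydroxy-6-methylbenzoate (CNP0323247.1)
Conditions: TBAF, AcOH (1:1), THF, 0 °C
Reagents that add atoms: none
Why: Aryl silyl ethers are cleaved rapidly by fluoride; the acetic acid buffer keeps the medium close to neutral, so the hindered ester, the epoxide and the dienone should be left intact.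

## Compound list

1 | D-glucal (1,5-anhydro-2-deoxy-D-arabino-hex-1-enitol) | C1=C[C@@H](O)[C@H](O)[C@@H](CO)O1 | starting material
2 | 3,6-bis-O-(tert-butyldimethylsilyl)-D-glucal | C1=C[C@@H](O[Si](C)(C)C(C)(C)C)[C@H](O)[C@@H](CO[Si](C)(C)C(C)(C)C)O1 | intermediate
3 | methyl 3,6-bis-O-(tert-butyldimethylsilyl)-2-deoxy-α-D-arabino-hexopyranoside | CO[C@@H]1C[C@@H](O[Si](C)(C)C(C)(C)C)[C@H](O)[C@@H](CO[Si](C)(C)C(C)(C)C)O1 | intermediate
4 | methyl 3,6-bis-O-(tert-butyldimethylsilyl)-2-deoxy-α-D-threo-hexopyranosid-4-ulose | CO[C@@H]1C[C@@H](O[Si](C)(C)C(C)(C)C)C(=O)[C@@H](CO[Si](C)(C)C(C)(C)C)O1 | intermediate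
5 | methyl 3,6-bis-O-(tert-butyldimethylsilyl)-2-deoxy-4-C-methyl-α-D-lyxo-hexopyranoside | CO[C@@H]1C[C@@H](O[Si](C)(C)C(C)(C)C)[C@@](C)(O)[C@@H](CO[Si](C)(C)C(C)(C)C)O1 | intermediate
6 | methyl 3-O-(tert-butyldimethylsilyl)-2-deoxy-4-C-methyl-α-D-lyxo-hexopyranoside | CO[C@@H]1C[C@@H](O[Si](C)(C)C(C)(C)C)[C@@](C)(O)[C@@H](CO)O1 | intermediate
7 | methyl 3-O-(tert-butyldimethylsilyl)-2,6-dideoxy-6-iodo-4-C-methyl-α-D-lyxo-hexopyranoside | CO[C@@H]1C[C@@H](O[Si](C)(C)C(C)(C)C)[C@@](C)(O)[C@@H](CI)O1 | intermediate
8 | methyl 3-O-(tert-butyldimethylsilyl)-2,6-dideoxy-4-C-methyl-β-L-erythro-hex-5-enopyranoside | CO[C@@H]1C[C@@H](O[Si](C)(C)C(C)(C)C)[C@@](C)(O)C(=C)O1 | intermediate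
9 | (3R,4R)-3-(tert-butyldimethylsilyloxy)-4-hydroxy-4-methyl-5-oxo-6-(trifluoroacetoxymercurio)hexanal | O=CC[C@@H](O[Si](C)(C)C(C)(C)C)[C@@](C)(O)C(=O)C[Hg]OC(=O)C(F)(F)F | intermediate (not isolated)
10 | (2R,3R,5R)-3-(tert-butyldimethylsilyloxy)-2,5-dihydroxy-2-methylcyclohexan-1-one | CC(C)(C)[Si](C)(C)O[C@@H]1C[C@@H](O)CC(=O)[C@]1(C)O | intermediate
11 | (1R,3R,4R)-3-(tert-butyldimethylsilyloxy)-4-hydroxy-4-methyl-5-oxocyclohexyl methanesulfonate | CC(C)(C)[Si](C)(C)O[C@@H]1C[C@@H](OS(C)(=O)=O)CC(=O)[C@]1(C)O | intermediate (not isolated)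
12 | (5R,6R)-5-(tert-butyldimethylsilyloxy)-6-hydroxy-6-methylcyclohex-2-en-1-one | CC(C)(C)[Si](C)(C)O[C@@H]1CC=CC(=O)[C@]1(C)O | intermediate
13 | (5R,6R)-5-(tert-butyldimethylsilyloxy)-6-hydroxy-2-(hydroxymethyl)-6-methylcyclohex-2-en-1-one | CC(C)(C)[Si](C)(C)O[C@@H]1CC=C(CO)C(=O)[C@]1(C)O | intermediate
14 | (5R,6R)-5-(tert-butyldimethylsilyloxy)-2-[(tert-butyldimethylsilyloxy)methyl]-6-hydroxy-6-methylcyclohex-2-en-1-one | CC(C)(C)[Si](C)(C)O[C@@H]1CC=C(CO[Si](C)(C)C(C)(C)C)C(=O)[C@]1(C)O | intermediate
15 | (2R,3R)-3-(tert-butyldimethylsilyloxy)-6-[(tert-butyldimethylsilyloxy)methyl]-2-hydroxy-2-methyl-5-(4,4,5,5-tetramethyl-1,3,2-dioxaborolan-2-yl)cyclohexan-1-one (mixture at C5 and C6) | CC(C)(C)[Si](C)(C)O[C@@H]1CC(B2OC(C)(C)C(C)(C)O2)C(CO[Si](C)(C)C(C)(C)C)C(=O)[C@]1(C)O | intermediate (not isolated)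
16 | (2R,3R)-3-(tert-butyldimethylsilyloxy)-6-[(tert-butyldimethylsilyloxy)methyl]-2,5-dihydroxy-2-methylcyclohexan-1-one (mixture at C5 and C6) | CC(C)(C)[Si](C)(C)O[C@@H]1CC(O)C(CO[Si](C)(C)C(C)(C)C)C(=O)[C@]1(C)O | intermediate
17 | (4R,5R)-5-(tert-butyldimethylsilyloxy)-2-[(tert-butyldimethylsilyloxy)methyl]-4-hydroxy-4-methylcyclohexane-1,3-dione (drawn as the diketo form; enolised) | CC(C)(C)[Si](C)(C)O[C@@H]1CC(=O)C(CO[Si](C)(C)C(C)(C)C)C(=O)[C@]1(C)O | intermediate
18 | (4R,5R)-5-(tert-butyldimethylsilyloxy)-2-[(tert-butyldimethylsilyloxy)methyl]-4-hydroxy-4-methyl-3-oxocyclohex-1-en-1-yl trifluoromethanesulfonate | CC(C)(C)[Si](C)(C)O[C@@H]1CC(OS(=O)(=O)C(F)(F)F)=C(CO[Si](C)(C)C(C)(C)C)C(=O)[C@]1(C)O | intermediate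
19 | (E)-but-2-en-1-ol | C/C=C/CO | starting material
20 | [(2R,3R)-3-methyloxiran-2-yl]methanol | OC[C@H]1O[C@@H]1C | intermediate
21 | (2S,3R)-3-methyloxirane-2-carbaldehyde | O=C[C@H]1O[C@@H]1C | intermediate (not isolated)
22 | (2R,3R)-2-ethynyl-3-methyloxirane | C#C[C@H]1O[C@@H]1C | intermediate
23 | (5R,6R)-5-(tert-butyldimethylsilyloxy)-2-[(tert-butyldimethylsilyloxy)methyl]-6-hydroxy-6-methyl-3-{[(2R,3R)-3-methyloxiran-2-yl]ethynyl}cyclohex-2-en-1-one | CC(C)(C)[Si](C)(C)O[C@@H]1CC(C#C[C@H]2O[C@@H]2C)=C(CO[Si](C)(C)C(C)(C)C)C(=O)[C@]1(C)O | intermediate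
24 | (5R,6R)-5-(tert-butyldimethylsilyloxy)-6-hydroxy-2-(hydroxymethyl)-6-methyl-3-{[(2R,3R)-3-methyloxiran-2-yl]ethynyl}cyclohex-2-en-1-one | CC(C)(C)[Si](C)(C)O[C@@H]1CC(C#C[C@H]2O[C@@H]2C)=C(CO)C(=O)[C@]1(C)O | intermediate (not isolated)
25 | (6R,7R)-6-(tert-butyldimethylsilyloxy)-7-hydroxy-7-methyl-3-[(2S,3R)-3-methyloxiran-2-yl]-6,7-dihydro-1H-isochromen-8(5H)-one | CC(C)(C)[Si](C)(C)O[C@@H]1CC2=C(COC([C@H]3O[C@@H]3C)=C2)C(=O)[C@]1(C)O | intermediate (not isolated)
26 | (6R,7R)-6,7-dihydroxy-7-methyl-3-[(2S,3R)-3-methyloxiran-2-yl]-6,7-dihydro-1H-isochromen-8(5H)-one | O[C@@H]1CC2=C(COC([C@H]3O[C@@H]3C)=C2)C(=O)[C@]1(C)O | intermediate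
27 | orsellinic acid (2,4-dihydroxy-6-methylbenzoic acid) | Cc1cc(O)cc(O)c1C(=O)O | starting material
28 | tert-butyldimethylsilyl 2,4-bis(tert-butyldimethylsilyloxy)-6-methylbenzoate | Cc1cc(O[Si](C)(C)C(C)(C)C)cc(O[Si](C)(C)C(C)(C)C)c1C(=O)O[Si](C)(C)C(C)(C)C | intermediate
29 | 2,4-bis(tert-butyldimethylsilyloxy)-6-methylbenzoyl chloride | Cc1cc(O[Si](C)(C)C(C)(C)C)cc(O[Si](C)(C)C(C)(C)C)c1C(Cl)=O | intermediate (not isolated)
30 | (6R,7R)-7-hydroxy-7-methyl-3-[(2S,3R)-3-methyloxiran-2-yl]-8-oxo-5,6,7,8-tetrahydro-1H-isochromen-6-yl 2,4-bis(tert-butyldimethylsilyloxy)-6-methylbenzoate | Cc1cc(O[Si](C)(C)C(C)(C)C)cc(O[Si](C)(C)C(C)(C)C)c1C(=O)O[C@@H]1CC2=C(COC([C@H]3O[C@@H]3C)=C2)C(=O)[C@]1(C)O | intermediate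
31 | (6R,7R)-7-hydroxy-7-methyl-3-[(2S,3R)-3-methyloxiran-2-yl]-8-oxo-5,6,7,8-tetrahydro-1H-isochromen-6-yl 2,4-dihydroxy-6-methylbenzoate | Cc1cc(O)cc(O)c1C(=O)O[C@@H]1CC2=C(COC([C@H]3O[C@@H]3C)=C2)C(=O)[C@]1(C)O | target

## Step count and risks

Total: 21 steps. Longest linear sequence: 18 steps (steps 1 to 14, 17, 18, 20 and 21, from D-glucal 1).

**Step 8 (key step).** The most likely failure is acid-catalysed hydrolysis of the enol ether and the 2-deoxy glycoside outrunning oxymercuration, so that the sugar opens without closing to the carbocycle. Silyl loss under the trifluoroacetic acid released from the catalyst is a second danger. Both arise because a 2-deoxy glycoside is unusually acid-labile and the catalyst loading is low. The fallback turns the hydrolysis into the intended path. Setting out from 8, dilute aqueous acetic acid in THF would give (3R,4R)-3-(tert-butyldimethylsilyloxy)-4-hydroxy-4-methyl-5-oxohexanal F1. Intramolecular aldol condensation under pyrrolidinium acetate, in which only the methyl ketone can form a six-membered ring with the aldehyde, would then lead straight to enone 12.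

**Step 14.** Poor regioselectivity of O-sulfonylation would give a mixture of the two enol triflates. Loss of the silyloxymethyl oxygen from the enolised dione before it is trapped is a second risk. The two enolate oxygens differ only by the neighbouring quaternary centre. The fallback does not pass through the dione. Setting out from enone 14, the zinc acetylide of 22 (n-BuLi, ZnBr2) would be added in conjugate fashion under Me3SiOTf promotion, which traps the enolate and silylates the tertiary hydroxyl. This would give {[(5R,6R)-5-(tert-butyldimethylsilyloxy)-2-[(tert-butyldimethylsilyloxy)methyl]-6-methyl-3-{[(2R,3R)-3-methyloxiran-2-yl]ethynyl}-6-(trimethylsilyloxy)cyclohex-1-en-1-yl]oxy}trimethylsilane F2. Saegusa–Ito dehydrogenation with Pd(OAc)2 in MeCN would restore the C4a=C8a double bond and give (5R,6R)-5-(tert-butyldimethylsilyloxy)-2-[(tert-butyldimethylsilyloxy)methyl]-6-methyl-3-{[(2R,3R)-3-methyloxiran-2-yl]ethynyl}-6-(trimethylsilyloxy)cyclohex-2-en-1-one F3. The fluoride treatment of step 18 would then remove all three silyl groups and close ring B, returning to the route at 26.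

**Step 18.** Unbuffered fluoride is basic. It may cause retro-aldol cleavage of the C6–C7 bond once the C6 hydroxyl is free, epoxide opening by alkoxide, or elimination through C5, and the hindered C6 silyl ether may be cleaved incompletely. The fallback separates deprotection from ring closure. Setting out from 23, HF·pyridine buffered with pyridine would remove both silyl groups under non-basic conditions to give (5R,6R)-5,6-dihydroxy-2-(hydroxymethyl)-6-methyl-3-{[(2R,3R)-3-methyloxiran-2-yl]ethynyl}cyclohex-2-en-1-one F4. The isolated triol would then be closed by a catalytic amount of DBU in CH2Cl2, which generates only the more acidic primary alkoxide in low concentration, returning at 26.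

**Step 20.** Acylation may be slow because a 2,6-disubstituted aroyl chloride meets a secondary alcohol next to a quaternary carbon. Prolonged exposure to amine base then invites elimination through C5 or attack on the aryl silyl ethers. The fallback changes the acyl donor and the mechanism. Setting out from 27, acetone with trifluoroacetic anhydride and trifluoroacetic acid would give 7-hydroxy-2,2,5-trimethyl-4H-1,3-benzodioxin-4-one F5, and silylation would give 7-(tert-butyldimethylsilyloxy)-2,2,5-trimethyl-4H-1,3-benzodioxin-4-one F6. The sodium alkoxide of 26 (NaHMDS, THF, −78 °C) would open this dioxinone by transesterification and free the ortho-phenol in the same event, giving (6R,7R)-7-hydroxy-7-methyl-3-[(2S,3R)-3-methyloxiran-2-yl]-8-oxo-5,6,7,8-tetrahydro-1H-isochromen-6-yl 4-(tert-butyldimethylsilyloxy)-2-hydroxy-6-methylbenzoate F7. The conditions of step 21 would convert F7 into 31.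

**Step 4.** Facial selectivity may be poor, giving the equatorial alcohol (methyl axial, hydroxyl trans to O3), because only one axial hydrogen shields the opposite face. Enolisation with loss of the C6 silyloxy group is a lesser risk. The fallback builds the same centre by a reversible addition. Setting out from ketone 4, dimethylsulfoxonium methylide (Me3S(O)I, NaH, DMSO; Corey–Chaykovsky) adds reversibly and closes from the betaine with the new carbon equatorial. This would give the spiro-epoxide methyl 4,4'-anhydro-3,6-bis-O-(tert-butyldimethylsilyl)-2-deoxy-4-C-(hydroxymethyl)-α-D-lyxo-hexopyranoside F8 with axial oxygen. Opening at the methylene carbon with LiEt3BH would return to the route at 5.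

## Further compounds

F1 | step 8 | (3R,4R)-3-(tert-butyldimethylsilyloxy)-4-hydroxy-4-methyl-5-oxohexanal | O=CC[C@@H](O[Si](C)(C)C(C)(C)C)[C@@](C)(O)C(C)=O
F2 | step 14 | {[(5R,6R)-5-(tert-butyldimethylsilyloxy)-2-[(tert-butyldimethylsilyloxy)methyl]-6-methyl-3-{[(2R,3R)-3-methyloxiran-2-yl]ethynyl}-6-(trimethylsilyloxy)cyclohex-1-en-1-yl]oxy}trimethylsilane (mixture at C3) | CC(C)(C)[Si](C)(C)O[C@@H]1CC(C#C[C@H]2O[C@@H]2C)C(CO[Si](C)(C)C(C)(C)C)=C(O[Si](C)(C)C)[C@]1(C)O[Si](C)(C)C
F3 | step 14 | (5R,6R)-5-(tert-butyldimethylsilyloxy)-2-[(tert-butyldimethylsilyloxy)methyl]-6-methyl-3-{[(2R,3R)-3-methyloxiran-2-yl]ethynyl}-6-(trimethylsilyloxy)cyclohex-2-en-1-one | CC(C)(C)[Si](C)(C)O[C@@H]1CC(C#C[C@H]2O[C@@H]2C)=C(CO[Si](C)(C)C(C)(C)C)C(=O)[C@]1(C)O[Si](C)(C)C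
F4 | step 18 | (5R,6R)-5,6-dihydroxy-2-(hydroxymethyl)-6-methyl-3-{[(2R,3R)-3-methyloxiran-2-yl]ethynyl}cyclohex-2-en-1-one | O[C@@H]1CC(C#C[C@H]2O[C@@H]2C)=C(CO)C(=O)[C@]1(C)O
F5 | step 20 | 7-hydroxy-2,2,5-trimethyl-4H-1,3-benzodioxin-4-one | Cc1cc(O)cc2OC(C)(C)OC(=O)c12
F6 | step 20 | 7-(tert-butyldimethylsilyloxy)-2,2,5-trimethyl-4H-1,3-benzodioxin-4-one | Cc1cc(O[Si](C)(C)C(C)(C)C)cc2OC(C)(C)OC(=O)c12
F7 | step 20 | (6R,7R)-7-hydroxy-7-methyl-3-[(2S,3R)-3-methyloxiran-2-yl]-8-oxo-5,6,7,8-tetrahydro-1H-isochromen-6-yl 4-(tert-butyldimethylsilyloxy)-2-hydroxy-6-methylbenzoate | Cc1cc(O[Si](C)(C)C(C)(C)C)cc(O)c1C(=O)O[C@@H]1CC2=C(COC([C@H]3O[C@@H]3C)=C2)C(=O)[C@]1(C)O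
F8 | step 4 | methyl 4,4'-anhydro-3,6-bis-O-(tert-butyldimethylsilyl)-2-deoxy-4-C-(hydroxymethyl)-α-D-lyxo-hexopyranoside | CO[C@@H]1C[C@@H](O[Si](C)(C)C(C)(C)C)[C@]2(CO2)[C@@H](CO[Si](C)(C)C(C)(C)C)O1
A1 | alternative 1 | (3aR,7aR)-5-[(tert-butyldimethylsilyloxy)methyl]-2,2,3a-trimethyl-6-[(trimethylsilyl)ethynyl]-7,7a-dihydro-1,3-benzodioxol-4(3aH)-one | CC1(C)O[C@@H]2CC(C#C[Si](C)(C)C)=C(CO[Si](C)(C)C(C)(C)C)C(=O)[C@]2(C)O1
A2 | alternative 1 | (1R,5R)-3,3,5-trimethyl-2,4-dioxabicyclo[3.2.0]heptan-6-one | CC1(C)O[C@@H]2CC(=O)[C@]2(C)O1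
A3 | alternative 1 | tert-butyldimethyl{[5-(trimethylsilyl)penta-2,4-diyn-1-yl]oxy}silane | CC(C)(C)[Si](C)(C)OCC#CC#C[Si](C)(C)C
A4 | alternative 2 | (6R,7R)-6,7-bis(tert-butyldimethylsilyloxy)-7-methyl-3-[(2S,3R)-3-methyloxiran-2-yl]-6,7-dihydro-1H-isochromen-8(5H)-one | CC(C)(C)[Si](C)(C)O[C@@H]1CC2=C(COC([C@H]3O[C@@H]3C)=C2)C(=O)[C@]1(C)O[Si](C)(C)C(C)(C)C
A5 | alternative 2 | [(4R,5R)-4,5-bis(tert-butyldimethylsilyloxy)-2-chloro-5-methyl-6-oxocyclohex-1-en-1-yl]methyl acetate | CC(C)(C)[Si](C)(C)O[C@@H]1CC(Cl)=C(COC(C)=O)C(=O)[C@]1(C)O[Si](C)(C)C(C)(C)C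
A6 | alternative 2 | 1-[(2S,3R)-3-methyloxiran-2-yl]ethan-1-one | CC(=O)[C@H]1O[C@@H]1C
A7 | alternative 3 | (5R,6R)-5-(tert-butyldimethylsilyloxy)-2-[(tert-butyldimethylsilyloxy)methyl]-6-hydroxy-6-methyl-3-{[(2R,3R)-3-methyloxiran-2-yl]ethynyl}cyclohex-2-en-1-one | CC(C)(C)[Si](C)(C)O[C@@H]1CC(C#C[C@H]2O[C@@H]2C)=C(CO[Si](C)(C)C(C)(C)C)C(=O)[C@]1(C)O
A8 | alternative 3 | (1S,5R)-1-acetyl-5-(tert-butyldimethylsilyloxy)-2-[(tert-butyldimethylsilyloxy)methyl]-3-{[(2R,3R)-3-methyloxiran-2-yl]ethynyl}cyclopent-2-en-1-ol | CC(=O)[C@]1(O)C(CO[Si](C)(C)C(C)(C)C)=C(C#C[C@H]2O[C@@H]2C)C[C@H]1O[Si](C)(C)C(C)(C)C
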